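**Retrosynthetic overview**

1. Agrandol ⇐ aromatic Claisen ([3,3]) rearrangement of the 7-O-(1,1-dimethylallyl) ether of (2S)-5,7-dihydroxy-6-methoxyflavanone; the C8–prenyl bond is made last, at the only open ortho position.
2. That flavanone ⇐ its 5,7-dibenzyl ether ⇐ ring C closed by intramolecular Friedel–Crafts acylation (C4–C4a) of an (S)-3-aryloxy-3-phenylpropanoic acid.
3. The aryl ether (O1–C2) ⇐ Mitsunobu inversion between 3,5-bis(benzyloxy)-4-methoxyphenol and purchased ethyl (R)-3-hydroxy-3-phenylpropanoate, which supplies the only stereocentre.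
4. The phenol ⇐ benzylation, then Baeyer–Villiger/Dakin oxidation, of 3,5-dihydroxy-4-methoxybenzaldehyde; its mirror symmetry makes the etherification site and the ring closure unambiguous.
5. Ring order: rings A and B are bought; ring C is the only ring formed (step 5).

Assumption: the aldehyde of step 1, the hydroxy ester of step 3 and the carbonate of step 7 are taken as catalogue items.

**Route**

Step 1
Reactants: 1 3,5-dihydroxy-4-methoxybenzaldehyde
Product: 2 3,5-bis(benzyloxy)-4-methoxybenzaldehyde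
Conditions: BnBr (2.2 equiv), K2CO3 (2.5 equiv), DMF, 60 °C
Reagents that add atoms: benzyl bromide, BrCc1ccccc1
Why: Williamson etherification of both phenols masks the two flanking oxygens, so that only the oxygen created in step 2 can be alkylated in step 3.

Step 2
Reactants: 2 3,5-bis(benzyloxy)-4-methoxybenzaldehyde
Product: 4 3,5-bis(benzyloxy)-4-methoxyphenol, via aryl formate 3 (not isolated)
Conditions: mCPBA (1.3 equiv), CH2Cl2, rt; then K2CO3 (cat.), MeOH, rt
Reagents that add atoms: mCPBA (3-chloroperoxybenzoic acid), OOC(=O)c1cccc(Cl)c1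
Why: Baeyer–Villiger (Dakin-type) oxidation, in which the electron-rich aryl group migrates to give the formate that is methanolysed in the same flask, as in the known conversion of 3,4,5-trimethoxybenzaldehyde into the phenol.

Step 3
Reactants: 4 3,5-bis(benzyloxy)-4-methoxyphenol; 5 ethyl (3R)-3-hydroxy-3-phenylpropanoate
Product: 6 ethyl (3S)-3-[3,5-bis(benzyloxy)-4-methoxyphenoxy]-3-phenylpropanoate
Conditions: PPh3 (1.3 equiv), DIAD (1.3 equiv, slow addition), PhMe, 0 °C → rt
Reagents that add atoms: none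
Why: Mitsunobu etherification, an SN2 displacement of the activated benzylic alcohol by the phenoxide with inversion, turns the purchased (R) carbinol into the (S) aryl ether (future C2) using only achiral reagents.

Step 4
Reactants: 6 ethyl (3S)-3-[3,5-bis(benzyloxy)-4-methoxyphenoxy]-3-phenylpropanoate
Product: 7 (3S)-3-[3,5-bis(benzyloxy)-4-methoxyphenoxy]-3-phenylpropanoic acid
Conditions: LiOH·H2O (2 equiv), THF–H2O, 0 °C → rt; then cold 1 M HCl to pH 3
Reagents that add atoms: lithium hydroxide, [Li+].[OH-]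
Why: Saponification at low temperature is faster than E1cB loss of the aryloxide and does not touch the stereocentre.

Step 5
Reactants: 7 (3S)-3-[3,5-bis(benzyloxy)-4-methoxyphenoxy]-3-phenylpropanoic acid
Product: 9 (2S)-5,7-bis(benzyloxy)-6-methoxy-2-phenylchroman-4-one, via mixed trifluoroacetic anhydride 8 (not isolated)
Conditions: TFAA (2 equiv), CH2Cl2, 0 °C → rt; aq. NaHCO3 work-up
Reagents that add atoms: none
Why: Intramolecular Friedel–Crafts acylation occurs at the carbon ortho to the ether oxygen and ortho/para to the two benzyloxy groups; both ortho positions are equivalent, so only one chromanone can form, and the mild conditions leave C2 untouched.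

Step 6
Reactants: 9 (2S)-5,7-bis(benzyloxy)-6-methoxy-2-phenylchroman-4-one
Product: 10 (2S)-5,7-dihydroxy-6-methoxy-2-phenylchroman-4-one
Conditions: H2 (1 atm), Pd/C (10 wt%), EtOAc–MeOH, rt, stopped at full conversion
Reagents that add atoms: none
Why: Hydrogenolysis of the two aryl benzyl ethers is much faster than cleavage of the C2–O1 bond or reduction of the ketone, and it is done before any alkene is present.

Step 7
Reactants: 10 (2S)-5,7-dihydroxy-6-methoxy-2-phenylchroman-4-one
Product: 11 (2S)-5-hydroxy-6-methoxy-7-[(2-methylbut-3-en-2-yl)oxy]-2-phenylchroman-4-one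
Conditions: tert-butyl 2-methylbut-3-en-2-yl carbonate (1.5 equiv), Pd(PPh3)4 (5 mol%), THF, 0 °C
Reagents that add atoms: tert-butyl 2-methylbut-3-en-2-yl carbonate, CC(C)(C)OC(=O)OC(C)(C)C=C
Why: Tsuji–Trost O-allylation, in which zerovalent palladium ionises the carbonate and the acidic 7-phenoxide attacks the more substituted allyl terminus to give the tertiary ether; the chelated 5-OH does not react, and the near-neutral medium avoids ring opening to the chalcone.

Step 8
Reactants: 11 (2S)-5-hydroxy-6-methoxy-7-[(2-methylbut-3-en-2-yl)oxy]-2-phenylchroman-4-one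
Product: 13 agrandol [(2S)-5,7-dihydroxy-6-methoxy-8-(3-methylbut-2-en-1-yl)-2-phenylchroman-4-one], via C8 dienone 12 (not isolated)
Conditions: degassed PhMe, 110 °C, sealed tube
Reagents that add atoms: none
Why: Aromatic Claisen [3,3]-sigmatropic rearrangement delivers the allyl terminus to C8, the only free ortho position (attack at the methoxy-bearing C6 is reversible and unproductive), and the dienone tautomerises to the phenol; the neutral thermal conditions leave C2 (S) intact.

**Compound list**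

1 | 3,5-dihydroxy-4-methoxybenzaldehyde | COc1c(O)cc(C=O)cc1O | starting material
2 | 3,5-bis(benzyloxy)-4-methoxybenzaldehyde | COc1c(OCc2ccccc2)cc(C=O)cc1OCc1ccccc1 | intermediate
3 | 3,5-bis(benzyloxy)-4-methoxyphenyl formate | COc1c(OCc2ccccc2)cc(OC=O)cc1OCc1ccccc1 | intermediate
4 | 3,5-bis(benzyloxy)-4-methoxyphenol | COc1c(OCc2ccccc2)cc(O)cc1OCc1ccccc1 | intermediate
5 | ethyl (3R)-3-hydroxy-3-phenylpropanoate | CCOC(=O)C[C@H](c1ccccc1)O | starting material
6 | ethyl (3S)-3-[3,5-bis(benzyloxy)-4-methoxyphenoxy]-3-phenylpropanoate | CCOC(=O)C[C@@H](c1ccccc1)Oc1cc(OCc2ccccc2)c(OC)c(OCc2ccccc2)c1 | intermediate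
7 | (3S)-3-[3,5-bis(benzyloxy)-4-methoxyphenoxy]-3-phenylpropanoic acid | OC(=O)C[C@@H](c1ccccc1)Oc1cc(OCc2ccccc2)c(OC)c(OCc2ccccc2)c1 | intermediate
8 | (3S)-3-[3,5-bis(benzyloxy)-4-methoxyphenoxy]-3-phenylpropanoic trifluoroacetic anhydride | O=C(OC(=O)C(F)(F)F)C[C@@H](c1ccccc1)Oc1cc(OCc2ccccc2)c(OC)c(OCc2ccccc2)c1 | intermediate
9 | (2S)-5,7-bis(benzyloxy)-6-methoxy-2-phenylchroman-4-one | COc1c(OCc3ccccc3)cc2c(c1OCc1ccccc1)C(=O)C[C@@H](c1ccccc1)O2 | intermediate
10 | (2S)-5,7-dihydroxy-6-methoxy-2-phenylchroman-4-one | COc1c(O)cc2c(c1O)C(=O)C[C@@H](c1ccccc1)O2 | intermediate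
11 | (2S)-5-hydroxy-6-methoxy-7-[(2-methylbut-3-en-2-yl)oxy]-2-phenylchroman-4-one | COc1c(OC(C)(C)C=C)cc2c(c1O)C(=O)C[C@@H](c1ccccc1)O2 | intermediate
12 | (2S)-5-hydroxy-6-methoxy-8-(3-methylbut-2-en-1-yl)-2-phenyl-2,3-dihydrochromene-4,7(8H)-dione (both C8 epimers) | COC1=C(O)C2=C(O[C@H](c3ccccc3)CC2=O)C(CC=C(C)C)C1=O | intermediate
13 | agrandol, (2S)-5,7-dihydroxy-6-methoxy-8-(3-methylbut-2-en-1-yl)-2-phenylchroman-4-one | COc1c(O)c(CC=C(C)C)c2c(c1O)C(=O)C[C@@H](c1ccccc1)O2 | target

**Count and risks**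

Total step count: 8. Longest linear sequence: 8 steps (1 → 13); compound 5 is bought.

Most likely to fail, step 3: the alcohol is a benzylic β-hydroxy ester, so the activated intermediate can eliminate to ethyl cinnamate or lose some enantiopurity by ionisation. The fallback sets out from 4 and uses a carbinol with no acidifying carbonyl. Mitsunobu coupling of 4 with (R)-3-chloro-1-phenylpropan-1-ol (PPh3, DIAD, THF, 0 °C), an etherification well precedented for aryl 3-chloro-1-phenylpropyl ethers, gives (S)-1,3-bis(benzyloxy)-5-(3-chloro-1-phenylpropoxy)-2-methoxybenzene F1. KOAc with NaI (cat.) in DMF at 80 °C gives (3S)-3-[3,5-bis(benzyloxy)-4-methoxyphenoxy]-3-phenylpropyl acetate F2. K2CO3 in MeOH gives (3S)-3-[3,5-bis(benzyloxy)-4-methoxyphenoxy]-3-phenylpropan-1-ol F3. TEMPO (cat.) and PhI(OAc)2 in MeCN–H2O oxidise F3 to the acid, and the route is rejoined at 7.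

Second, step 5: acid could trigger retro-oxa-Michael loss of the phenol or erode C2 by ionisation of the benzylic ether. The fallback sets out from 7 and closes ring C with a nucleophilic arene instead of an electrophilic acyl group. NBS (1.0 equiv) in MeCN at 0 °C brominates one of the two equivalent activated positions to give (3S)-3-[3,5-bis(benzyloxy)-2-bromo-4-methoxyphenoxy]-3-phenylpropanoic acid F4. Coupling with HN(OMe)Me·HCl (EDC·HCl, i-Pr2NEt, CH2Cl2) gives (3S)-3-[3,5-bis(benzyloxy)-2-bromo-4-methoxyphenoxy]-N-methoxy-N-methyl-3-phenylpropanamide F5. Bromine–lithium exchange with t-BuLi (2.1 equiv, THF, −100 °C) and Parham-type cycloacylation onto the amide rejoin the route at 9.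

Third, step 7: the π-allyl complex could give the linear O-prenyl ether, or the tertiary ether could isomerise before isolation. The fallback sets out from 10 and builds the tertiary ether from an alkyne. Copper-catalysed O-alkylation with 3-chloro-3-methylbut-1-yne (CuCl2 1 mol%, DBU 1.1 equiv consumed by the 7-OH, MeCN, −5 °C) gives (2S)-5-hydroxy-6-methoxy-7-[(2-methylbut-3-yn-2-yl)oxy]-2-phenylchroman-4-one F6. Semi-hydrogenation (H2 1 atm, Pd/CaCO3 poisoned with Pb(OAc)2, quinoline, EtOAc) rejoins the route at 11.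

**Further compounds**

F1 | step 3 | (S)-1,3-bis(benzyloxy)-5-(3-chloro-1-phenylpropoxy)-2-methoxybenzene | ClCC[C@@H](c1ccccc1)Oc1cc(OCc2ccccc2)c(OC)c(OCc2ccccc2)c1
F2 | step 3 | (3S)-3-[3,5-bis(benzyloxy)-4-methoxyphenoxy]-3-phenylpropyl acetate | CC(=O)OCC[C@@H](c1ccccc1)Oc1cc(OCc2ccccc2)c(OC)c(OCc2ccccc2)c1
F3 | step 3 | (3S)-3-[3,5-bis(benzyloxy)-4-methoxyphenoxy]-3-phenylpropan-1-ol | OCC[C@@H](c1ccccc1)Oc1cc(OCc2ccccc2)c(OC)c(OCc2ccccc2)c1
F4 | step 5 | (3S)-3-[3,5-bis(benzyloxy)-2-bromo-4-methoxyphenoxy]-3-phenylpropanoic acid | OC(=O)C[C@@H](c1ccccc1)Oc1cc(OCc2ccccc2)c(OC)c(OCc2ccccc2)c1Br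
F5 | step 5 | (3S)-3-[3,5-bis(benzyloxy)-2-bromo-4-methoxyphenoxy]-N-methoxy-N-methyl-3-phenylpropanamide | CON(C)C(=O)C[C@@H](c1ccccc1)Oc1cc(OCc2ccccc2)c(OC)c(OCc2ccccc2)c1Br
F6 | step 7 | (2S)-5-hydroxy-6-methoxy-7-[(2-methylbut-3-yn-2-yl)oxy]-2-phenylchroman-4-one | COc1c(OC(C)(C)C#C)cc2c(c1O)C(=O)C[C@@H](c1ccccc1)O2
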